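**Plan**
- Retrosynthesis: cut the two ester C–O bonds (angelate at ring C3, senecioate at side-chain C3′), then the side chain (C3′–C4′ by allylboration, C5′=C6′ by cross-metathesis, the exo-methylene from formaldehyde), then the ring bonds C4–C5 and C1–C2 of the 7-oxabicyclo[4.1.0]heptan-2-one core.
- Enabling feature: in the six-membered ring, C5–C6–C1(CH3) is a latent butan-2-one unit (C6 at the ketone level between two enolisable carbons) and C2–C3–C4 is a latent enal (C2 aldehyde, C4 β-carbon). A 3-oxopentanoate and an enal therefore close the carbocycle in one flask by a Michael/aldol [3+3] annulation.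
- Forward: enal 3 by cross-metathesis; [3+3] annulation to cyclohexenone 7 (carbocycle); epoxidation and Wharton transposition move the oxygen from C6 to C2; directed epoxidation closes the oxirane ring; then the side chain and the two esters.
- Stereochemistry: C4 from the prolinol silyl ether catalyst in the Michael step; relayed to the C1/C6 epoxide through the trans epoxy ketone, the C2 carbinol and hydroxyl-directed epoxidation; C3′ from the isopinocampheyl allylborane; C3 by anti hydroxylation, then Mitsunobu inversion with angelic acid.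

Key step: step 2

Remark: compounds 1, 2, 4, 16 and 20 and all reagents named under Conditions, including (−)-B-allyldiisopinocampheylborane, are taken as purchased.

Ring locants in the names of 12–21 follow the target (C1 methyl-bearing oxirane carbon, C2 ketone, C3, C4 side-chain carbon, C5 CH2, C6 oxirane CH).

**Step 1**
Reactants: 1 4-(benzyloxy)but-1-ene; 2 (E)-but-2-enal (crotonaldehyde)
Product: 3 (E)-5-(benzyloxy)pent-2-enal
Conditions: second-generation Grubbs catalyst (H2IMes)(PCy3)Cl2Ru=CHPh (3 mol %), 2 (5 equiv), CH2Cl2, 40 °C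
Reagents that add atoms: none
Why: Olefin cross-metathesis of a terminal alkene with excess crotonaldehyde is a standard route to enals, and the E geometry is the thermodynamic outcome.

**Step 2**
Reactants: 3 (E)-5-(benzyloxy)pent-2-enal; 4 tert-butyl 3-oxopentanoate
Product: 7 (S)-5-[2-(benzyloxy)ethyl]-2-methylcyclohex-2-en-1-one, via Michael adduct 5 (not isolated), via cyclohexenone tert-butyl ester 6 (not isolated)
Conditions: (S)-2-{bis[3,5-bis(trifluoromethyl)phenyl](trimethylsilyloxy)methyl}pyrrolidine (10 mol %), toluene, rt; then p-TsOH·H2O (20 mol %), 80 °C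
Reagents that add atoms: none
Why: The pyrrolidine condenses with enal 3 to an E-iminium ion whose β-carbon (later ring C4) is attacked by the enol of keto ester 4 (its C2, later ring C5) on the face away from the diaryl(silyloxy)methyl group; hydrolysis releases aldehyde 5, and under TsOH the ethyl-ketone methylene (later C1) adds to the aldehyde carbon (later C2), water is lost to give 6, and the tert-butyl ester is cleaved and decarboxylated. The closest known reaction type is the diarylprolinol-silyl-ether-catalysed Michael/aldol-condensation/decarboxylation [3+3] synthesis of 5-substituted cyclohex-2-enones from enals and tert-butyl 3-oxoalkanoates. The six-membered ring closes in the aldol step in a 6-(enolendo)-exo-trig mode. The only stereocenter that survives, the side-chain-bearing carbon, is set in the Michael step by the catalyst, and the S catalyst should give the S configuration; the other centres of 5 are erased by dehydration and decarboxylation. The step needs 1,4- over 1,2-addition, which the soft doubly activated nucleophile and iminium activation secure. It also needs a single aldol regiochemistry, secured because only the ketone methylene reaches the aldehyde through a six-membered transition state (the other enolisable positions would give four-membered rings).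

**Step 3**
Reactants: 7 (S)-5-[2-(benzyloxy)ethyl]-2-methylcyclohex-2-en-1-one
Product: 8 (1R,4R,6R)-4-[2-(benzyloxy)ethyl]-1-methyl-7-oxabicyclo[4.1.0]heptan-2-one (epoxide trans to the side chain)
Conditions: 30% aq. H2O2, NaOH (0.2 equiv), MeOH, 0 °C
Reagents that add atoms: hydrogen peroxide, OO
Why: Weitz–Scheffer nucleophilic epoxidation, in which hydroperoxide adds axially to the enone β-carbon anti to the C5 substituent and the enolate closes the oxirane, so the epoxide should form trans to the side chain as in the carvone series.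

**Step 4**
Reactants: 8 (1R,4R,6R)-4-[2-(benzyloxy)ethyl]-1-methyl-7-oxabicyclo[4.1.0]heptan-2-one
Product: 9 (1R,5R)-5-[2-(benzyloxy)ethyl]-2-methylcyclohex-2-en-1-ol (hydroxyl trans to the side chain)
Conditions: N2H4·H2O (3 equiv), AcOH (cat.), MeOH, 0 °C to rt
Reagents that add atoms: none
Why: Wharton transposition, in which the hydrazone of the epoxy ketone fragments with loss of N2 to the transposed allylic alcohol; the C–O bond at the former epoxide CH is not broken, so the carbinol stays trans to the side chain.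

**Step 5**
Reactants: 9 (1R,5R)-5-[2-(benzyloxy)ethyl]-2-methylcyclohex-2-en-1-ol
Product: 10 (1R,2R,4R,6S)-4-[2-(benzyloxy)ethyl]-1-methyl-7-oxabicyclo[4.1.0]heptan-2-ol (hydroxyl and epoxide cis to each other, both trans to the side chain)
Conditions: VO(acac)2 (5 mol %), t-BuOOH (decane solution), CH2Cl2, 0 °C to rt
Reagents that add atoms: tert-butyl hydroperoxide, CC(C)(C)OO
Why: Hydroxyl-directed vanadium-catalysed epoxidation delivers oxygen syn to the pseudo-axial allylic alcohol, which sets both oxirane stereocenters trans to the side chain.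

**Step 6**
Reactants: 10 (1R,2R,4R,6S)-4-[2-(benzyloxy)ethyl]-1-methyl-7-oxabicyclo[4.1.0]heptan-2-ol
Product: 11 (1R,2R,4R,6S)-4-(2-hydroxyethyl)-1-methyl-7-oxabicyclo[4.1.0]heptan-2-ol
Conditions: H2 (1 atm), Pd/C (10%), EtOAc, rt
Reagents that add atoms: none
Why: Hydrogenolysis of the benzyl ether at the only stage without a C=C bond; the isolated trisubstituted oxirane should not be reduced under these conditions.

**Step 7**
Reactants: 11 (1R,2R,4R,6S)-4-(2-hydroxyethyl)-1-methyl-7-oxabicyclo[4.1.0]heptan-2-ol
Product: 12 2-[(1S,4R,6S)-1-methyl-2-oxo-7-oxabicyclo[4.1.0]heptan-4-yl]acetaldehyde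
Conditions: Dess–Martin periodinane (3 equiv), pyridine, CH2Cl2, 0 °C to rt
Reagents that add atoms: none
Why: Dess–Martin oxidation converts the primary and the secondary alcohol in one operation without touching the oxirane; no stereocenter is formed or lost.

**Step 8**
Reactants: 12 2-[(1S,4R,6S)-1-methyl-2-oxo-7-oxabicyclo[4.1.0]heptan-4-yl]acetaldehyde
Product: 13 2-[(1S,4S,6S)-1-methyl-2-oxo-7-oxabicyclo[4.1.0]heptan-4-yl]prop-2-enal
Conditions: 37% aq. HCHO, pyrrolidine (10 mol %), EtCO2H (10 mol %), i-PrOH, 45 °C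
Reagents that add atoms: formaldehyde, C=O
Why: Amine-catalysed α-methylenation of an aldehyde (Mannich condensation and elimination) runs through the aldehyde enamine, so the hindered ring ketone should be left alone; the C4 descriptor changes only by priority.

**Step 9**
Reactants: 13 2-[(1S,4S,6S)-1-methyl-2-oxo-7-oxabicyclo[4.1.0]heptan-4-yl]prop-2-enal
Product: 14 (1S,4S,6S)-4-[(3S)-3-hydroxyhexa-1,5-dien-2-yl]-1-methyl-7-oxabicyclo[4.1.0]heptan-2-one
Conditions: (−)-Ipc2B(allyl) (from (+)-α-pinene), Et2O, −78 °C; then HOCH2CH2NH2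
Reagents that add atoms: (−)-B-allyldiisopinocampheylborane, C=CCB([C@@H]1C[C@@H]2C[C@H]([C@H]1C)C2(C)C)[C@@H]1C[C@@H]2C[C@H]([C@H]1C)C2(C)C
Why: Asymmetric allylboration through a chair-like six-membered transition state; this reagent should add to the Si face of the aldehyde and give the S carbinol under reagent control, and the aldehyde reacts far faster than the hindered ketone at −78 °C.

**Step 10**
Reactants: 14 (1S,4S,6S)-4-[(3S)-3-hydroxyhexa-1,5-dien-2-yl]-1-methyl-7-oxabicyclo[4.1.0]heptan-2-one
Product: 15 (1S,4S,6S)-4-[(3S)-3-hydroxy-6-methylhepta-1,5-dien-2-yl]-1-methyl-7-oxabicyclo[4.1.0]heptan-2-one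
Conditions: 2-methylbut-2-ene (excess), second-generation Grubbs catalyst (H2IMes)(PCy3)Cl2Ru=CHPh (5 mol %), CH2Cl2, 40 °C
Reagents that add atoms: 2-methylbut-2-ene, CC=C(C)C
Why: Cross-metathesis of the monosubstituted alkene with 2-methylbut-2-ene installs the prenyl terminus, while the 1,1-disubstituted alkene is too hindered to take part.

**Step 11**
Reactants: 15 (1S,4S,6S)-4-[(3S)-3-hydroxy-6-methylhepta-1,5-dien-2-yl]-1-methyl-7-oxabicyclo[4.1.0]heptan-2-one; 16 3-methylbut-2-enoyl chloride
Product: 17 (3S)-6-methyl-2-[(1S,4S,6S)-1-methyl-2-oxo-7-oxabicyclo[4.1.0]heptan-4-yl]hepta-1,5-dien-3-yl 3-methylbut-2-enoate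
Conditions: pyridine, DMAP (cat.), CH2Cl2, 0 °C
Reagents that add atoms: none
Why: Acylation of the secondary allylic alcohol with the acid chloride under nucleophilic catalysis proceeds at oxygen, so the carbinol configuration is retained.

**Step 12**
Reactants: 17 (3S)-6-methyl-2-[(1S,4S,6S)-1-methyl-2-oxo-7-oxabicyclo[4.1.0]heptan-4-yl]hepta-1,5-dien-3-yl 3-methylbut-2-enoate
Product: 19 (3S)-2-[(1S,3R,4R,6S)-3-hydroxy-1-methyl-2-oxo-7-oxabicyclo[4.1.0]heptan-4-yl]-6-methylhepta-1,5-dien-3-yl 3-methylbut-2-enoate, via lithium enolate 18 (not isolated)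
Conditions: LiN(SiMe3)2 (1.1 equiv), THF, −78 °C; 2-(phenylsulfonyl)-3-phenyloxaziridine; then AcOH
Reagents that add atoms: 2-(phenylsulfonyl)-3-phenyloxaziridine, O=S(=O)(c1ccccc1)N1OC1c1ccccc1
Why: Enolate oxidation with an N-sulfonyloxaziridine, in which the amide base should remove a ketone α-hydrogen at C3 (the only enolisable position) faster than the ester γ-hydrogens and the oxidant approaches anti to the adjacent C4 substituent, giving the 3,4-trans ketol.

**Step 13**
Reactants: 19 (3S)-2-[(1S,3R,4R,6S)-3-hydroxy-1-methyl-2-oxo-7-oxabicyclo[4.1.0]heptan-4-yl]-6-methylhepta-1,5-dien-3-yl 3-methylbut-2-enoate; 20 (Z)-2-methylbut-2-enoic acid (angelic acid)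
Product: 21 (1S,3S,4R,6S)-1-methyl-4-{(3S)-6-methyl-3-[(3-methylbut-2-enoyl)oxy]hepta-1,5-dien-2-yl}-2-oxo-7-oxabicyclo[4.1.0]heptan-3-yl (2Z)-2-methylbut-2-enoate
Conditions: PPh3, DIAD, toluene, 0 °C to rt
Reagents that add atoms: none
Why: Mitsunobu esterification, in which the carboxylate displaces the oxyphosphonium group α to the ketone by SN2 with inversion to give the 3,4-cis angelate; the Z acid is never activated at its carbonyl and so should not isomerise.

**Compound list**
1 | 4-(benzyloxy)but-1-ene | C=CCCOCc1ccccc1 | starting material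
2 | (E)-but-2-enal | C/C=C/C=O | starting material
3 | (E)-5-(benzyloxy)pent-2-enal | O=C/C=C/CCOCc1ccccc1 | intermediate
4 | tert-butyl 3-oxopentanoate | CCC(=O)CC(=O)OC(C)(C)C | starting material
5 | Michael adduct, tert-butyl (3R)-3-[2-(benzyloxy)ethyl]-5-oxo-2-propanoylpentanoate (C2 epimers, not isolated) | O=CC[C@@H](CCOCc1ccccc1)C(C(=O)OC(C)(C)C)C(=O)CC | intermediate
6 | cyclohexenone tert-butyl ester, tert-butyl (6S)-6-[2-(benzyloxy)ethyl]-3-methyl-2-oxocyclohex-3-ene-1-carboxylate (C1 epimers, not isolated) | CC1=CC[C@@H](CCOCc2ccccc2)C(C(=O)OC(C)(C)C)C1=O | intermediate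
7 | (S)-5-[2-(benzyloxy)ethyl]-2-methylcyclohex-2-en-1-one | CC1=CC[C@@H](CCOCc2ccccc2)CC1=O | intermediate
8 | (1R,4R,6R)-4-[2-(benzyloxy)ethyl]-1-methyl-7-oxabicyclo[4.1.0]heptan-2-one | O(CC[C@H]1CC(=O)[C@]2(C)O[C@@H]2C1)Cc1ccccc1 | intermediate
9 | (1R,5R)-5-[2-(benzyloxy)ethyl]-2-methylcyclohex-2-en-1-ol | O(CC[C@H]1CC=C(C)[C@H](O)C1)Cc1ccccc1 | intermediate
10 | (1R,2R,4R,6S)-4-[2-(benzyloxy)ethyl]-1-methyl-7-oxabicyclo[4.1.0]heptan-2-ol | O(CC[C@H]1C[C@@H]2O[C@]2(C)[C@H](O)C1)Cc1ccccc1 | intermediate
11 | (1R,2R,4R,6S)-4-(2-hydroxyethyl)-1-methyl-7-oxabicyclo[4.1.0]heptan-2-ol | OCC[C@H]1C[C@@H]2O[C@]2(C)[C@H](O)C1 | intermediate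
12 | 2-[(1S,4R,6S)-1-methyl-2-oxo-7-oxabicyclo[4.1.0]heptan-4-yl]acetaldehyde | O=CC[C@H]1C[C@@H]2O[C@]2(C)C(=O)C1 | intermediate
13 | 2-[(1S,4S,6S)-1-methyl-2-oxo-7-oxabicyclo[4.1.0]heptan-4-yl]prop-2-enal | C=C(C=O)[C@H]1C[C@@H]2O[C@]2(C)C(=O)C1 | intermediate
14 | (1S,4S,6S)-4-[(3S)-3-hydroxyhexa-1,5-dien-2-yl]-1-methyl-7-oxabicyclo[4.1.0]heptan-2-one | C=C([C@H](CC=C)O)[C@H]1C[C@@H]2O[C@]2(C)C(=O)C1 | intermediate
15 | (1S,4S,6S)-4-[(3S)-3-hydroxy-6-methylhepta-1,5-dien-2-yl]-1-methyl-7-oxabicyclo[4.1.0]heptan-2-one | C=C([C@H](CC=C(C)C)O)[C@H]1C[C@@H]2O[C@]2(C)C(=O)C1 | intermediate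
16 | 3-methylbut-2-enoyl chloride | CC(C)=CC(=O)Cl | starting material
17 | (3S)-6-methyl-2-[(1S,4S,6S)-1-methyl-2-oxo-7-oxabicyclo[4.1.0]heptan-4-yl]hepta-1,5-dien-3-yl 3-methylbut-2-enoate | C=C([C@H](CC=C(C)C)OC(=O)C=C(C)C)[C@H]1C[C@@H]2O[C@]2(C)C(=O)C1 | intermediate
18 | lithium enolate of 17 (C2–C3 enolate, not isolated) | C=C([C@H](CC=C(C)C)OC(=O)C=C(C)C)[C@H]1C[C@@H]2O[C@]2(C)C([O-])=C1.[Li+] | intermediate
19 | (3S)-2-[(1S,3R,4R,6S)-3-hydroxy-1-methyl-2-oxo-7-oxabicyclo[4.1.0]heptan-4-yl]-6-methylhepta-1,5-dien-3-yl 3-methylbut-2-enoate (3,4-trans ketol) | C=C([C@H](CC=C(C)C)OC(=O)C=C(C)C)[C@H]1C[C@@H]2O[C@]2(C)C(=O)[C@@H]1O | intermediate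
20 | (Z)-2-methylbut-2-enoic acid | C/C=C(/C)C(=O)O | starting material
21 | (1S,3S,4R,6S)-1-methyl-4-{(3S)-6-methyl-3-[(3-methylbut-2-enoyl)oxy]hepta-1,5-dien-2-yl}-2-oxo-7-oxabicyclo[4.1.0]heptan-3-yl (2Z)-2-methylbut-2-enoate | C=C([C@H](CC=C(C)C)OC(=O)C=C(C)C)[C@H]1C[C@@H]2O[C@]2(C)C(=O)[C@H]1OC(=O)/C(C)=C\C | target

**Count**
Total steps: 13. Longest linear sequence: 13 (fully linear; 2, 4, 16 and 20 enter as purchased partners).

**Steps most likely to fail**

Step 13. The carboxylate must attack C3 from the face that carries the C4 side chain, so the displacement may be slow and give way to elimination towards C4 or to substitution with retention. The fallback sets the C3 centre by protonation from the open face instead of substitution from the hindered one. It sets out from 19: silylation (Et3SiCl, imidazole, CH2Cl2) should give the 3,4-trans triethylsilyl ether F1. Deprotonation at C3 with LiN(SiMe3)2 at −78 °C and quench of the enolate with 2,6-di-tert-butylphenol, which delivers the proton anti to the C4 substituent, should give the 3,4-cis silyl ether F2. AcOH/THF/H2O removes the silyl group to give the 3,4-cis ketol F3. Acylation of F3 with 20 through its mixed anhydride (2,4,6-trichlorobenzoyl chloride, Et3N, toluene, 80 °C, no DMAP) proceeds with retention and comes back to the route at 21.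

Step 12. The amide base may deprotonate the senecioate γ-positions in competition with the ketone, and the oxidant may approach with poor facial selectivity. The fallback avoids the strong base and replaces steps 12 and 13 together. It sets out from 17: soft enolisation (Me3SiOTf, Et3N, CH2Cl2, 0 °C) should give the trimethylsilyl enol ether F4. N-Bromosuccinimide at −78 °C brominates the enol ether anti to the C4 substituent, faster than the isolated alkenes, to give the 3,4-trans α-bromo ketone F5. Displacement of bromide with cesium (Z)-2-methylbut-2-enoate in DMF (SN2 next to the carbonyl, inversion) comes back to the route at 21.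

Step 2. The hot acid stage may erode material by slow ring closure or by side reactions of the aldehyde, and the ethyl ketone may cyclise sluggishly. The fallback separates decarboxylation from ring closure and avoids strong acid at high temperature. It sets out from 4 and 3: 4 is cleaved with CF3CO2H in CH2Cl2 to 3-oxopentanoic acid F6. F6 is added to 3 under the same prolinol silyl ether catalyst, where conjugate addition is followed by loss of CO2 to give (3R)-3-[2-(benzyloxy)ethyl]-5-oxoheptanal F7. Intramolecular aldol condensation of F7 with pyrrolidinium acetate in toluene comes back to the route at 7.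

**Further compounds**
F1 | step 13 | 3,4-trans triethylsilyl ether of 19 | C=C([C@H](CC=C(C)C)OC(=O)C=C(C)C)[C@H]1C[C@@H]2O[C@]2(C)C(=O)[C@@H]1O[Si](CC)(CC)CC
F2 | step 13 | 3,4-cis triethylsilyl ether (C3 epimer of F1) | C=C([C@H](CC=C(C)C)OC(=O)C=C(C)C)[C@H]1C[C@@H]2O[C@]2(C)C(=O)[C@H]1O[Si](CC)(CC)CC
F3 | step 13 | 3,4-cis ketol (C3 epimer of 19) | C=C([C@H](CC=C(C)C)OC(=O)C=C(C)C)[C@H]1C[C@@H]2O[C@]2(C)C(=O)[C@H]1O
F4 | step 12 | trimethylsilyl enol ether of 17 (C2=C3) | C=C([C@H](CC=C(C)C)OC(=O)C=C(C)C)[C@H]1C[C@@H]2O[C@]2(C)C(O[Si](C)(C)C)=C1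
F5 | step 12 | 3,4-trans 3-bromo ketone derived from 17 | C=C([C@H](CC=C(C)C)OC(=O)C=C(C)C)[C@H]1C[C@@H]2O[C@]2(C)C(=O)[C@@H]1Br
F6 | step 2 | 3-oxopentanoic acid | CCC(=O)CC(=O)O
F7 | step 2 | (3R)-3-[2-(benzyloxy)ethyl]-5-oxoheptanal | O=CC[C@@H](CCOCc1ccccc1)CC(=O)CC
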